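## Retrosynthetic overview

1. Ainsliadimer B (22) ← bis(dimethylamine) adduct 20, in which both α-methylene lactones are masked; they are released last.
2. C10–OH and C14H2 ← reductive γ-oxygenation of ring dienone 18 ← loss of HNO2 from nitro enone 17 (the nitro group is a traceless activator).
3. Spiro-cyclohexene ring (the only ring built, formed after the fragment union) ← C2–C4′ bond by intramolecular Pd-catalysed ketone α-alkenylation of vinyl iodide 14.
4. Key union: C14–C15′ bond by intermolecular nitronate Michael addition of nitroalkane 13 (unit 1) to exocyclic enone 4 (unit 2).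
5. Both fragments come from dehydrocostus lactone 1 through the common amino enone 4; the two 5/7/5 guaianolide ring systems are taken intact from 1.

Assumption: dehydrocostus lactone (bulk isolate of costus root oil) counts as the commercial starting material; guaianolide numbering is used (primes = unit 2), and centres formed as inconsequential mixtures and later destroyed or reset (C3, C10, C14 of unit 1, C4′ of 14) are left undefined in the SMILES.

## Route

Step 1
Reactants: 1 dehydrocostus lactone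
Product: 2 3-epizaluzanin C (3α-hydroxydehydrocostus lactone)
Conditions: SeO2 (0.5 equiv), t-BuOOH (2 equiv), CH2Cl2, rt
Reagents that add atoms: tert-butyl hydroperoxide, CC(C)(C)OO
Why: Sharpless SeO2 allylic oxidation (ene reaction then [2,3] shift) hydroxylates C3 next to the C4 exocyclic alkene from the convex α-face; this centre is removed in step 3.

Step 2
Reactants: 2 3-epizaluzanin C
Product: 3 amino alcohol (13-dimethylamino-11βH-dihydro-3-epizaluzanin C)
Conditions: Me2NH (2 M in THF, 3 equiv), MeOH, 0 °C to rt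
Reagents that add atoms: dimethylamine, CNC
Why: Aza-Michael addition to the α-methylene-γ-butyrolactone (the only acceptor) masks it; protonation of the lactone enolate from the less hindered face gives 11βH, a centre destroyed again in step 17.

Step 3
Reactants: 3 amino alcohol
Product: 4 amino enone (13-dimethylamino-11βH-dihydrodehydrozaluzanin C)
Conditions: Dess–Martin periodinane (1.3 equiv), CH2Cl2, 0 °C to rt
Reagents that add atoms: none
Why: Dess–Martin oxidation of the allylic alcohol gives the exocyclic C4=C15 enone and tolerates the tertiary amine.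

Step 4
Reactants: 4 amino enone
Product: 6 15-hydroxy ketone (4βH), via 15-boryl ketone 5 (not isolated)
Conditions: B2pin2 (1.1 equiv), CuCl (5 mol%), NaOt-Bu (10 mol%), DPEphos (5 mol%), MeOH (2 equiv), THF, rt; then NaBO3·4H2O, THF/H2O, rt
Reagents that add atoms: sodium perborate, [Na+].[O-]OB=O
Why: Copper-catalysed conjugate borylation of the sole Michael acceptor followed by stereoretentive C–B oxidation is a formal hydration of the enone; C4, α to the ketone, equilibrates to the more stable 4βH epimer (CH2OH α, trans to C6).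

Step 5
Reactants: 6 15-hydroxy ketone
Product: 7 15-O-TBDPS ketone
Conditions: t-BuPh2SiCl, imidazole, DMF, rt
Reagents that add atoms: tert-butyl(chloro)diphenylsilane, CC(C)(C)[Si](Cl)(c1ccccc1)c1ccccc1
Why: Silylation of the primary alcohol blocks retro-aldol and dehydration of the β-hydroxy ketone.

Step 6
Reactants: 7 15-O-TBDPS ketone
Product: 9 1,10(14)-dien-3-one, via trimethylsilyl enol ether 8 (not isolated)
Conditions: LiN(i-Pr)2 (1.05 equiv), Me3SiCl, THF, −78 °C; then Pd(OAc)2 (1.1 equiv), MeCN, rt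
Reagents that add atoms: none
Why: Kinetic deprotonation at the less hindered C2 methylene and silylation, then Saegusa–Ito dehydrogenation (β-hydride loss from C1), give the C1=C2 enone conjugated with C10=C14.

Step 7
Reactants: 9 1,10(14)-dien-3-one
Product: 10 2-iodo-1,10(14)-dien-3-one
Conditions: I2 (2 equiv), pyridine, CH2Cl2, rt
Reagents that add atoms: iodine, II
Why: Johnson α-iodination of the enone (pyridine conjugate addition, iodination at C2, elimination) installs the vinyl iodide needed for ring closure.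

Step 8
Reactants: 10 2-iodo-1,10(14)-dien-3-one
Product: 11 2-iodo-14-nitro-1-en-3-one
Conditions: NaNO2 (4 equiv), AcOH (6 equiv), THF, 0 °C to rt
Reagents that add atoms: sodium nitrite, [Na+].[O-]N=O
Why: Conjugate 1,6-addition of nitrite (as HNO2, through nitrogen) to the unhindered terminal C14 of the linear dienone, then tautomerisation to the conjugated enone, gives a vinylogous β-nitro ketone; C10 forms as an inconsequential epimer mixture.

Step 9
Reactants: 11 2-iodo-14-nitro-1-en-3-one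
Product: 12 2-iodo-14-nitro-1-en-3-ol
Conditions: NaBH4, CeCl3·7H2O, MeOH, −40 °C
Reagents that add atoms: none
Why: Luche 1,2-reduction removes the enone, so the nitro compound can no longer lose HNO2 under base; the C3 epimers are inconsequential.

Step 10
Reactants: 12 2-iodo-14-nitro-1-en-3-ol
Product: 13 3-O-triethylsilyl ether (nitroalkane donor)
Conditions: Et3SiOTf, 2,6-lutidine, CH2Cl2, −78 °C
Reagents that add atoms: triethylsilyl trifluoromethanesulfonate, CC[Si](CC)(CC)OS(=O)(=O)C(F)(F)F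
Why: Silylation of the allylic alcohol prevents palladium-mediated redox chemistry of a free 2-iodoallylic alcohol in step 12.

Step 11
Reactants: 13 nitroalkane donor; 4 amino enone (1.2 equiv)
Product: 14 Michael adduct (C14–C15′ linked γ-nitro ketone)
Conditions: DBU (0.2 equiv), MeCN, 0 °C to rt
Reagents that add atoms: none
Why: Nitro-Michael addition: the nitronate of 13 (its only acidic C–H) adds to the unhindered exocyclic β-carbon C15′ of enone 4 and joins the two guaianolide fragments; the new centres C14 and C4′ are mixtures that are later erased (C14) or reset (C4′).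

Step 12
Reactants: 14 Michael adduct
Product: 15 spiro-cyclised dimer (C2–C4′ bond)
Conditions: Pd(PPh3)4 (20 mol%), KOPh (3 equiv), THF, 70 °C
Reagents that add atoms: none
Why: Intramolecular Pd-catalysed ketone α-alkenylation: the reversibly formed enolate can reach the C2–Pd centre only through C4′ (six-membered ring; C2′ would need an eight-membered ring), and C–C reductive elimination on the convex α-face of the cis-fused unit 2 cyclopentanone sets the spiro centre (C2 α, C15′ β).

Step 13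
Reactants: 15 spiro-cyclised dimer
Product: 16 spiro dimer 3-ol
Conditions: HF·pyridine, pyridine, THF, 0 °C
Reagents that add atoms: none
Why: The secondary triethylsilyl ether is cleaved much faster than the primary tert-butyldiphenylsilyl ether under buffered HF·pyridine.

Step 14
Reactants: 16 spiro dimer 3-ol
Product: 17 spiro dimer 14-nitro-1-en-3-one
Conditions: MnO2 (20 equiv), CH2Cl2, rt
Reagents that add atoms: none
Why: MnO2 oxidises the allylic alcohol chemoselectively to the C1=C2 enone.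

Step 15
Reactants: 17 spiro dimer 14-nitro-1-en-3-one
Product: 18 spiro dimer 1,10(14)-dien-3-one
Conditions: DBU (2 equiv), CH2Cl2, 0 °C to rt
Reagents that add atoms: none
Why: Vinylogous E1cB elimination of HNO2 (nitro as leaving group): deprotonation at C10, γ to the enone and β to the nitro group and so more acidic than C5–H, expels nitrite and gives the ring dienone, while C4 stays in its stable 4βH configuration.

Step 16
Reactants: 18 spiro dimer 1,10(14)-dien-3-one
Product: 20 bis(dimethylamine) adduct of ainsliadimer B, via trimethylsilyl dienol ether 19 (not isolated)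
Conditions: [(Ph3P)CuH]6 (0.3 equiv), Me3SiCl (3 equiv), THF, −40 to 0 °C; then Bu4NF, O2, P(OEt)3, THF, −40 °C; then Bu4NF/AcOH, rt
Reagents that add atoms: dioxygen, O=O
Why: Copper hydride 1,6-conjugate reduction (hydride to the unhindered C14, the β-carbon C1 being fully substituted) with silyl trapping, then dienolate autoxidation at the γ-carbon C10 with phosphite reduction of the hydroperoxide, installs the tertiary alcohol from the ring face opposite the bulky C5′ branch of the spiro centre (10β-OH, expected major); fluoride also removes the C15 silyl ether.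

Step 17
Reactants: 20 bis(dimethylamine) adduct of ainsliadimer B
Product: 22 ainsliadimer B, via bis(trimethylammonium) diiodide 21 (not isolated)
Conditions: MeI (excess), MeCN, rt; then NaHCO3 (aq), CH2Cl2, rt
Reagents that add atoms: none
Why: Exhaustive N-methylation followed by mild-base Hofmann-type (E1cB) elimination of trimethylamine regenerates both α-methylene-γ-butyrolactones without disturbing the β-hydroxy ketone, the enone or the tertiary alcohol.

## Compound list

1 | dehydrocostus lactone (guaia-4(15),10(14),11(13)-trien-12,6α-olide; 1αH, 5αH, 6βH, 7αH) | C=C3CC[C@H]1C(=C)CC[C@H]2C(=C)C(=O)O[C@@H]2[C@H]13 | starting material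

2 | 3-epizaluzanin C (3α-hydroxy derivative of 1) | C=C3[C@H](O)C[C@H]1C(=C)CC[C@H]2C(=C)C(=O)O[C@@H]2[C@H]13 | intermediate

3 | amino alcohol: 13-(dimethylamino)-11βH,13-dihydro-3-epizaluzanin C | C=C3[C@H](O)C[C@H]1C(=C)CC[C@H]2[C@H](CN(C)C)C(=O)O[C@@H]2[C@H]13 | intermediate

4 | amino enone: 13-(dimethylamino)-11βH,13-dihydrodehydrozaluzanin C (3-ketone, exocyclic C4=C15) | C=C3C(=O)C[C@H]1C(=C)CC[C@H]2[C@H](CN(C)C)C(=O)O[C@@H]2[C@H]13 | intermediate

5 | 15-boryl ketone: 15-(pinacolatoboryl)-4βH,15-dihydro derivative of 4 | CC4(C)OB(C[C@@H]3C(=O)C[C@H]1C(=C)CC[C@H]2[C@H](CN(C)C)C(=O)O[C@@H]2[C@H]13)OC4(C)C | intermediate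

6 | 15-hydroxy ketone: 4βH, CH2OH α | OC[C@@H]3C(=O)C[C@H]1C(=C)CC[C@H]2[C@H](CN(C)C)C(=O)O[C@@H]2[C@H]13 | intermediate

7 | 15-O-tert-butyldiphenylsilyl ether of 6 | CC(C)(C)[Si](c1ccccc1)(c1ccccc1)OC[C@@H]3C(=O)C[C@H]1C(=C)CC[C@H]2[C@H](CN(C)C)C(=O)O[C@@H]2[C@H]13 | intermediate

8 | trimethylsilyl enol ether of 7 (C2=C3) | CC(C)(C)[Si](c1ccccc1)(c1ccccc1)OC[C@@H]3C(O[Si](C)(C)C)=C[C@H]1C(=C)CC[C@H]2[C@H](CN(C)C)C(=O)O[C@@H]2[C@H]13 | intermediate

9 | 1,10(14)-dien-3-one (C1=C2 enone conjugated with exocyclic C10=C14) | CC(C)(C)[Si](c1ccccc1)(c1ccccc1)OC[C@@H]3C(=O)C=C1C(=C)CC[C@H]2[C@H](CN(C)C)C(=O)O[C@@H]2[C@H]13 | intermediate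

10 | 2-iodo derivative of 9 | CC(C)(C)[Si](c1ccccc1)(c1ccccc1)OC[C@@H]3C(=O)C(I)=C1C(=C)CC[C@H]2[C@H](CN(C)C)C(=O)O[C@@H]2[C@H]13 | intermediate

11 | 2-iodo-14-nitro-1-en-3-one (C10–H, epimer mixture) | CC(C)(C)[Si](c1ccccc1)(c1ccccc1)OC[C@@H]3C(=O)C(I)=C1C(C[N+](=O)[O-])CC[C@H]2[C@H](CN(C)C)C(=O)O[C@@H]2[C@H]13 | intermediate

12 | 2-iodo-14-nitro-1-en-3-ol (C3 and C10 epimers) | CC(C)(C)[Si](c1ccccc1)(c1ccccc1)OC[C@@H]3C(O)C(I)=C1C(C[N+](=O)[O-])CC[C@H]2[C@H](CN(C)C)C(=O)O[C@@H]2[C@H]13 | intermediate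

13 | 3-O-triethylsilyl ether of 12 (nitroalkane donor, unit 1) | CC(C)(C)[Si](c1ccccc1)(c1ccccc1)OC[C@@H]3C(O[Si](CC)(CC)CC)C(I)=C1C(C[N+](=O)[O-])CC[C@H]2[C@H](CN(C)C)C(=O)O[C@@H]2[C@H]13 | intermediate

14 | Michael adduct: C14 of 13 bonded to C15′ of 4 (γ-nitro ketone; mixtures at C3, C10, C14, C4′) | CC(C)(C)[Si](c1ccccc1)(c1ccccc1)OC[C@@H]3C(O[Si](CC)(CC)CC)C(I)=C1C(C(CC6C(=O)C[C@H]4C(=C)CC[C@H]5[C@H](CN(C)C)C(=O)O[C@@H]5[C@H]46)[N+](=O)[O-])CC[C@H]2[C@H](CN(C)C)C(=O)O[C@@H]2[C@H]13 | intermediate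

15 | spiro-cyclised dimer: new C2–C4′ bond, C4′ quaternary (C2 α, C15′ β), 3-OTES, 14-nitro | CN(C)C[C@@H]1C(=O)O[C@@H]2[C@@H]3C4=C(C(O[Si](CC)(CC)CC)[C@H]3CO[Si](c5ccccc5)(c6ccccc6)C(C)(C)C)[C@]3(CC([N+](=O)[O-])C4CC[C@@H]12)C(=O)C[C@H]1C(=C)CC[C@H]2[C@H](CN(C)C)C(=O)O[C@@H]2[C@H]13 | intermediate

16 | spiro dimer 3-ol | CN(C)C[C@@H]1C(=O)O[C@@H]2[C@@H]3C4=C(C(O)[C@H]3CO[Si](c5ccccc5)(c6ccccc6)C(C)(C)C)[C@]3(CC([N+](=O)[O-])C4CC[C@@H]12)C(=O)C[C@H]1C(=C)CC[C@H]2[C@H](CN(C)C)C(=O)O[C@@H]2[C@H]13 | intermediate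

17 | spiro dimer 14-nitro-1-en-3-one | CN(C)C[C@@H]1C(=O)O[C@@H]2[C@@H]3C4=C(C(=O)[C@H]3CO[Si](c5ccccc5)(c6ccccc6)C(C)(C)C)[C@]3(CC([N+](=O)[O-])C4CC[C@@H]12)C(=O)C[C@H]1C(=C)CC[C@H]2[C@H](CN(C)C)C(=O)O[C@@H]2[C@H]13 | intermediate

18 | spiro dimer 1,10(14)-dien-3-one (C10=C14 inside the new six-membered ring) | CN(C)C[C@@H]1C(=O)O[C@@H]2[C@@H]3C4=C(C(=O)[C@H]3CO[Si](c5ccccc5)(c6ccccc6)C(C)(C)C)[C@]3(CC=C4CC[C@@H]12)C(=O)C[C@H]1C(=C)CC[C@H]2[C@H](CN(C)C)C(=O)O[C@@H]2[C@H]13 | intermediate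

19 | trimethylsilyl dienol ether (C2=C3–OSiMe3, C1=C10, C14H2) | CN(C)C[C@@H]1C(=O)O[C@@H]2[C@@H]3C=4C(=C(O[Si](C)(C)C)[C@H]3CO[Si](c5ccccc5)(c6ccccc6)C(C)(C)C)[C@]3(CCC4CC[C@@H]12)C(=O)C[C@H]1C(=C)CC[C@H]2[C@H](CN(C)C)C(=O)O[C@@H]2[C@H]13 | intermediate

20 | bis(dimethylamine) adduct of ainsliadimer B (13,13′-bis(dimethylamino)-11βH,11′βH; 10β-OH; 15-OH) | CN(C)C[C@@H]1C(=O)O[C@@H]2[C@@H]3C4=C(C(=O)[C@H]3CO)[C@]3(CC[C@]4(O)CC[C@@H]12)C(=O)C[C@H]1C(=C)CC[C@H]2[C@H](CN(C)C)C(=O)O[C@@H]2[C@H]13 | intermediate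

21 | bis(trimethylammonium) diiodide of 20 | C[N+](C)(C)C[C@@H]1C(=O)O[C@@H]2[C@@H]3C4=C(C(=O)[C@H]3CO)[C@]3(CC[C@]4(O)CC[C@@H]12)C(=O)C[C@H]1C(=C)CC[C@H]2[C@H](C[N+](C)(C)C)C(=O)O[C@@H]2[C@H]13.[I-].[I-] | intermediate

22 | ainsliadimer B | C=C1C(=O)O[C@@H]2[C@@H]3C4=C(C(=O)[C@H]3CO)[C@]3(CC[C@]4(O)CC[C@@H]12)C(=O)C[C@H]1C(=C)CC[C@H]2C(=C)C(=O)O[C@@H]2[C@H]13 | target

## Step count and risks

Total steps: 17. Longest linear sequence: 17 (1 → 22; acceptor 4 is reached after three steps and used twice, as precursor of unit 1 and as unit 2).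

The three steps most likely to fail:

Step 8 (1,6-addition of nitrite). Conjugate addition of HNO2 is known for simple enones but not for such a dienone, and O-attack or 1,4-addition could compete. The fallback leaves the dehydrogenation, iodination and nitrite sequence and sets out from ketone 7. Radical nitration of the isolated C10=C14 alkene (AgNO2, TEMPO, 4 Å MS, ClCH2CH2Cl, 70 °C) gives the exocyclic nitroalkene F1. Catalytic DBU in CH2Cl2 then moves the double bond through the allyl nitronate and the C3 dienol into conjugation with the ketone, giving the 14-nitro-1-en-3-one F2. α-Iodination of F2 (I2, pyridine) comes back to the route at 11.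

Step 12 (Pd-catalysed spiro closure). A congested quaternary centre is formed next to a tetrasubstituted vinyl iodide, and protodeiodination or retro-Michael cleavage could win. The fallback closes the ring by a radical instead and sets out from 14. Me3SiCl, NaI and Et3N in MeCN give the more substituted silyl enol ether F3. (Me3Si)3SiH and AIBN in toluene at 80 °C generate the C2 vinyl radical, which adds 6-exo to C4′ of the enol ether and gives the cyclised silyl ether F4. K2CO3 in MeOH frees the C3′ alcohol F5, and Dess–Martin oxidation of F5 returns to the route at 15.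

Step 16 (reductive γ-oxygenation). Hydride could be delivered 1,4 instead of 1,6, oxygen could enter at C2, and the facial selectivity at C10 may be modest; a 10α-epimer would have to be removed by chromatography. The fallback replaces the copper hydride and dienolate sequence by hydrogen-atom-transfer hydration and sets out from 18. Mn(dpm)3 (cat.), PhSiH3 and O2 in i-PrOH at 0 °C, then P(OEt)3, transfer a hydrogen atom to C14 and trap the resulting C10 radical with O2, giving the 10-hydroxy silyl ether F6. Bu4NF/AcOH then removes the silyl group and comes back to the route at 20.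

## Further compounds

F1 | step 8 | exocyclic nitroalkene (14-nitro-10(14)-en-3-one, 15-OTBDPS) | CC(C)(C)[Si](c1ccccc1)(c1ccccc1)OC[C@@H]3C(=O)C[C@H]1C(=C[N+](=O)[O-])CC[C@H]2[C@H](CN(C)C)C(=O)O[C@@H]2[C@H]13
F2 | step 8 | 14-nitro-1-en-3-one (de-iodo analogue of 11) | CC(C)(C)[Si](c1ccccc1)(c1ccccc1)OC[C@@H]3C(=O)C=C1C(C[N+](=O)[O-])CC[C@H]2[C@H](CN(C)C)C(=O)O[C@@H]2[C@H]13
F3 | step 12 | trimethylsilyl enol ether of 14 (C3′=C4′) | CC(C)(C)[Si](c1ccccc1)(c1ccccc1)OC[C@@H]3C(O[Si](CC)(CC)CC)C(I)=C1C(C(CC6=C(O[Si](C)(C)C)C[C@H]4C(=C)CC[C@H]5[C@H](CN(C)C)C(=O)O[C@@H]5[C@H]46)[N+](=O)[O-])CC[C@H]2[C@H](CN(C)C)C(=O)O[C@@H]2[C@H]13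
F4 | step 12 | cyclised 3′-O-trimethylsilyl ether (C2–C4′ bond formed) | CN(C)C[C@@H]1C(=O)O[C@@H]2[C@@H]3C4=C(C(O[Si](CC)(CC)CC)[C@H]3CO[Si](c5ccccc5)(c6ccccc6)C(C)(C)C)[C@]3(CC([N+](=O)[O-])C4CC[C@@H]12)C(O[Si](C)(C)C)C[C@H]1C(=C)CC[C@H]2[C@H](CN(C)C)C(=O)O[C@@H]2[C@H]13
F5 | step 12 | cyclised 3′-alcohol | CN(C)C[C@@H]1C(=O)O[C@@H]2[C@@H]3C4=C(C(O[Si](CC)(CC)CC)[C@H]3CO[Si](c5ccccc5)(c6ccccc6)C(C)(C)C)[C@]3(CC([N+](=O)[O-])C4CC[C@@H]12)C(O)C[C@H]1C(=C)CC[C@H]2[C@H](CN(C)C)C(=O)O[C@@H]2[C@H]13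
F6 | step 16 | 10β-hydroxy 15-O-TBDPS ether of 20 | CN(C)C[C@@H]1C(=O)O[C@@H]2[C@@H]3C4=C(C(=O)[C@H]3CO[Si](c5ccccc5)(c6ccccc6)C(C)(C)C)[C@]3(CC[C@]4(O)CC[C@@H]12)C(=O)C[C@H]1C(=C)CC[C@H]2[C@H](CN(C)C)C(=O)O[C@@H]2[C@H]13
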